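**Retrosynthetic overview**
- The target comes from a tris-MOM flavanone by one acidic deprotection.
- The C2–aryl bond, and with it the only stereocentre, comes from a ligand-controlled Pd(II) conjugate addition of a B-ring arylboronic acid to a 7-O-MOM-8-prenylchromone.
- The chromone is built from acyclic partners in one operation: [4+2] benzannulation of a 2-prenyl Brassard-type diene with diethynyl ketone (ring A), then 6-endo oxa-Michael closure of the o-hydroxyaryl ynone (ring C).
- The diene comes from methyl acetoacetate and prenyl bromide; the boronic acid comes from catechol by MOM-directed ortho-prenylation and sterically controlled C–H borylation.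
- Ring order: A, then C in the same flask; ring B is bought as catechol.

Assumption: the Pd/t-BuPyOx catalyst is taken to show the same facial preference on chromones as on cyclic enones ((S)-ligand gives the (R)-2-arylchromanone), so the (R)-ligand is specified for the (2S) product; penta-1,4-diyn-3-ol is taken as a purchasable starting material.

**Route**

Step 1
Reactants: 1 methyl acetoacetate; 2 prenyl bromide (1-bromo-3-methylbut-2-ene)
Product: 3 methyl 2-acetyl-5-methylhex-4-enoate (racemic)
Conditions: K2CO3, acetone, reflux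
Reagents that add atoms: none
Why: Acetoacetic ester C-alkylation of the β-keto ester enolate with a reactive allylic bromide, mono-alkylation favoured with 1 equiv of 2; the stereocentre is racemic and is erased in step 2.

Step 2
Reactants: 3 methyl 2-acetyl-5-methylhex-4-enoate
Product: 4 methyl 3-(methoxymethoxy)-2-(3-methylbut-2-enyl)but-2-enoate (E/Z mixture)
Conditions: NaH, THF/DMPU, 0 °C; MOMCl, 0 °C → rt
Reagents that add atoms: chloromethyl methyl ether, COCCl
Why: Enolate O-alkylation (Williamson-type enol ether formation), favoured for a hard chloromethyl ether on an α-substituted enolate in a dipolar medium; the alkene geometry is lost again in step 3.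

Step 3
Reactants: 4 methyl 3-(methoxymethoxy)-2-(3-methylbut-2-enyl)but-2-enoate
Product: 5 1-methoxy-3-(methoxymethoxy)-2-(3-methylbut-2-enyl)-1-(trimethylsilyloxy)buta-1,3-diene
Conditions: LDA, THF, −78 °C; TMSCl, −78 °C → rt; used crude
Reagents that add atoms: chlorotrimethylsilane, C[Si](C)(C)Cl
Why: Kinetic γ-deprotonation of the β-alkoxy enoate and O-silylation of the dienolate give the silyl ketene acetal, the same vinylogous enolisation used to make Brassard's diene.

Step 4
Reactants: 6 penta-1,4-diyn-3-ol
Product: 7 penta-1,4-diyn-3-one (diethynyl ketone)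
Conditions: activated MnO2, CH2Cl2, 0 °C → rt; filtered and used at once as a solution
Reagents that add atoms: none
Why: MnO2 oxidation of a doubly propargylic alcohol; the volatile, polymerisation-prone ynone is never concentrated.

Step 5
Reactants: 5 1-methoxy-3-(methoxymethoxy)-2-(3-methylbut-2-enyl)-1-(trimethylsilyloxy)buta-1,3-diene; 7 penta-1,4-diyn-3-one
Product: 10 7-(methoxymethoxy)-8-(3-methylbut-2-enyl)-4H-chromen-4-one, via cycloadduct ketal 8 (not isolated), via o-hydroxyaryl ynone 9 (not isolated)
Conditions: 5 added slowly to 7 (1.5 equiv), PhMe/CH2Cl2, −20 °C → rt; then K2CO3 (0.2 equiv), MeOH, 0 °C → rt; AcOH quench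
Reagents that add atoms: none
Why: Proposed new method: the Brassard-type diene 5 adds its nucleophilic CH2 terminus to the β-carbon of one ynone unit of 7 in a [4+2] cycloaddition (closest precedent: the Danishefsky/Brassard Diels–Alder resorcinol synthesis from 1,1,3-trioxygenated dienes and alkynyl ketones) to give ketal 8, in which the ester carbon has become C8a; catalytic methanolysis of the O–Si bond collapses the ketal with loss of methoxide (caught as MeOSiMe3) and tautomerisation gives phenoxide 9 (ring A), whose oxygen then closes ring C by 6-endo-dig oxa-Michael addition to the second ynone, the standard o-hydroxyaryl ynone to chromone closure; diene polarisation places the acyl group ortho to the ketene-acetal oxygen and the prenyl group between the two oxygens, and no stereocentre remains in 10.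

Step 6
Reactants: 11 catechol
Product: 12 1,2-bis(methoxymethoxy)benzene
Conditions: NaH, DMF, 0 °C; MOMCl, 0 °C → rt
Reagents that add atoms: chloromethyl methyl ether, COCCl
Why: Williamson etherification of both phenoxides (MOM protection); MOM directs the metalation in step 7 and is removed by acid at the end.

Step 7
Reactants: 12 1,2-bis(methoxymethoxy)benzene; 2 prenyl bromide
Product: 13 1,2-bis(methoxymethoxy)-3-(3-methylbut-2-enyl)benzene
Conditions: n-BuLi, THF, 0 °C; CuI (10 mol%), 2, −78 °C → rt
Reagents that add atoms: none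
Why: Directed ortho-metalation by the MOM ether followed by copper-catalysed SN2 allylation of the aryllithium gives the linear prenyl arene.

Step 8
Reactants: 13 1,2-bis(methoxymethoxy)-3-(3-methylbut-2-enyl)benzene
Product: 15 [3,4-bis(methoxymethoxy)-5-(3-methylbut-2-enyl)phenyl]boronic acid, via pinacol boronate 14 (not isolated)
Conditions: [Ir(OMe)(cod)]2 (1.5 mol%), dtbpy (3 mol%), B2pin2 (0.55 equiv), THF, 60 °C; then NaIO4, NH4OAc, acetone/H2O, rt
Reagents that add atoms: bis(pinacolato)diboron, CC1(C)OB(OC1(C)C)B1OC(C)(C)C(C)(C)O1; water, O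
Why: Iridium-catalysed aromatic C–H borylation is sterically controlled and goes to C5, the only ring C–H without an ortho substituent; oxidative cleavage of the pinacol ester with periodate releases the boronic acid.

Step 9
Reactants: 10 7-(methoxymethoxy)-8-(3-methylbut-2-enyl)-4H-chromen-4-one; 15 [3,4-bis(methoxymethoxy)-5-(3-methylbut-2-enyl)phenyl]boronic acid
Product: 16 (2S)-2-[3,4-bis(methoxymethoxy)-5-(3-methylbut-2-enyl)phenyl]-7-(methoxymethoxy)-8-(3-methylbut-2-enyl)-2,3-dihydro-4H-chromen-4-one
Conditions: Pd(OCOCF3)2 (5 mol%), (R)-t-BuPyOx (6 mol%), NH4PF6 (30 mol%), H2O (5 equiv), 15 (2 equiv), ClCH2CH2Cl, 60 °C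
Reagents that add atoms: none
Why: Pd(II)-catalysed enantioselective conjugate addition of an arylboronic acid to a chromone (pyridine-oxazoline system): the aryl-palladium inserts the C2=C3 bond on the face set by the ligand and the Pd enolate is protonated by water, which sets C2 as S.

Step 10
Reactants: 16 (2S)-2-[3,4-bis(methoxymethoxy)-5-(3-methylbut-2-enyl)phenyl]-7-(methoxymethoxy)-8-(3-methylbut-2-enyl)-2,3-dihydro-4H-chromen-4-one
Product: 17 (2S)-2-[3,4-dihydroxy-5-(3-methylbut-2-enyl)phenyl]-7-hydroxy-8-(3-methylbut-2-enyl)-2,3-dihydro-4H-chromen-4-one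
Conditions: 3 M HCl (aq)/MeOH 1:4, 50 °C
Reagents that add atoms: none
Why: Acid-catalysed acetal exchange removes all three MOM ethers; the flavanone stereocentre is stable to acid because racemisation is a base-mediated retro-oxa-Michael, and mild conditions limit cyclisation of the o-prenylphenols to chromans.

**Compound list**
1 | methyl acetoacetate | CC(=O)CC(=O)OC | starting material
2 | prenyl bromide (1-bromo-3-methylbut-2-ene) | CC(C)=CCBr | starting material
3 | methyl 2-acetyl-5-methylhex-4-enoate (racemic) | CC(=O)C(CC=C(C)C)C(=O)OC | intermediate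
4 | methyl 3-(methoxymethoxy)-2-(3-methylbut-2-enyl)but-2-enoate (E/Z mixture) | COCOC(C)=C(CC=C(C)C)C(=O)OC | intermediate
5 | 1-methoxy-3-(methoxymethoxy)-2-(3-methylbut-2-enyl)-1-(trimethylsilyloxy)buta-1,3-diene | C=C(OCOC)C(CC=C(C)C)=C(OC)O[Si](C)(C)C | intermediate
6 | penta-1,4-diyn-3-ol | C#CC(O)C#C | starting material
7 | penta-1,4-diyn-3-one | C#CC(=O)C#C | intermediate
8 | 1-[6-methoxy-4-(methoxymethoxy)-5-(3-methylbut-2-enyl)-6-(trimethylsilyloxy)cyclohexa-1,4-dien-1-yl]prop-2-yn-1-one (racemic) | COC1(O[Si](C)(C)C)C(C(=O)C#C)=CCC(OCOC)=C1CC=C(C)C | intermediate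
9 | 1-[2-hydroxy-4-(methoxymethoxy)-3-(3-methylbut-2-enyl)phenyl]prop-2-yn-1-one | C#CC(=O)c1ccc(OCOC)c(CC=C(C)C)c1O | intermediate
10 | 7-(methoxymethoxy)-8-(3-methylbut-2-enyl)-4H-chromen-4-one | O=c1ccoc2c(CC=C(C)C)c(OCOC)ccc12 | intermediate
11 | catechol (benzene-1,2-diol) | Oc1ccccc1O | starting material
12 | 1,2-bis(methoxymethoxy)benzene | COCOc1ccccc1OCOC | intermediate
13 | 1,2-bis(methoxymethoxy)-3-(3-methylbut-2-enyl)benzene | COCOc1cccc(CC=C(C)C)c1OCOC | intermediate
14 | 2-[3,4-bis(methoxymethoxy)-5-(3-methylbut-2-enyl)phenyl]-4,4,5,5-tetramethyl-1,3,2-dioxaborolane | COCOc1cc(B2OC(C)(C)C(C)(C)O2)cc(CC=C(C)C)c1OCOC | intermediate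
15 | [3,4-bis(methoxymethoxy)-5-(3-methylbut-2-enyl)phenyl]boronic acid | COCOc1cc(B(O)O)cc(CC=C(C)C)c1OCOC | intermediate
16 | (2S)-2-[3,4-bis(methoxymethoxy)-5-(3-methylbut-2-enyl)phenyl]-7-(methoxymethoxy)-8-(3-methylbut-2-enyl)-2,3-dihydro-4H-chromen-4-one | CC(C)=CCc1cc([C@@H]2CC(=O)c3ccc(OCOC)c(CC=C(C)C)c3O2)cc(OCOC)c1OCOC | intermediate
17 | (2S)-2-[3,4-dihydroxy-5-(3-methylbut-2-enyl)phenyl]-7-hydroxy-8-(3-methylbut-2-enyl)-2,3-dihydro-4H-chromen-4-one | CC(C)=CCc1cc([C@@H]2CC(=O)c3ccc(O)c(CC=C(C)C)c3O2)cc(O)c1O | target

**Totals**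
Total step count: 10. Longest linear sequence: 6 steps (steps 1, 2, 3, 5, 9, 10).

**Three steps most likely to fail**

Step 5 (one-pot formation of rings A and C). The diynone is unstable, can react twice, and the ketal could aromatise thermally with loss of silanol to a dead-end 2-methoxyaryl ynone. Fallback: setting out from diene 5, the same Diels–Alder/methanolysis is run with commercial but-3-yn-2-one to give the acetophenone 1-[2-hydroxy-4-(methoxymethoxy)-3-(3-methylbut-2-enyl)phenyl]ethanone F1. This is condensed with DMF dimethyl acetal to the enaminone (E)-3-(dimethylamino)-1-[2-hydroxy-4-(methoxymethoxy)-3-(3-methylbut-2-enyl)phenyl]prop-2-en-1-one F2, which is closed with acetic acid, so that ring C is made in a separate operation and the route is rejoined at chromone 10.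

Step 9 (enantioselective conjugate addition). The electron-rich, 8-substituted chromone may react slowly, and the ee or the sense of induction may not meet the need. Fallback: setting out from chromone 10 and boronic acid 15, a Pd(II)-catalysed oxidative Heck-type C2-arylation (Pd(OCOCF3)2, benzoquinone or O2) gives the flavone 2-[3,4-bis(methoxymethoxy)-5-(3-methylbut-2-enyl)phenyl]-7-(methoxymethoxy)-8-(3-methylbut-2-enyl)-4H-chromen-4-one F3. Its C2=C3 bond is then reduced by copper hydride with a chiral bisphosphine (Cu(OAc)2, DTBM-SEGPHOS antipode chosen for 2S, (EtO)2MeSiH, t-BuOH), so that hydride rather than aryl delivery sets C2, and the route is rejoined at flavanone 16.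

Step 8 (C–H borylation next to a prenyl group). The iridium catalyst may hydroborate or isomerise the trisubstituted alkene, or borylate ortho to OMOM. Fallback: setting out from catechol 11, bromination (NBS, MeCN) gives 4-bromobenzene-1,2-diol F4. Ortho-C-prenylation of its sodium phenoxide with prenyl bromide 2 in toluene gives 5-bromo-3-(3-methylbut-2-enyl)benzene-1,2-diol F5, which is MOM-protected to 5-bromo-1,2-bis(methoxymethoxy)-3-(3-methylbut-2-enyl)benzene F6. Bromine–lithium exchange (n-BuLi, −78 °C), B(OiPr)3 and aqueous work-up then rejoin the route at boronic acid 15, the boron position being fixed by the halogen instead of by sterics.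

**Further compounds**
F1 | step 5 | 1-[2-hydroxy-4-(methoxymethoxy)-3-(3-methylbut-2-enyl)phenyl]ethanone | CC(=O)c1ccc(OCOC)c(CC=C(C)C)c1O
F2 | step 5 | (E)-3-(dimethylamino)-1-[2-hydroxy-4-(methoxymethoxy)-3-(3-methylbut-2-enyl)phenyl]prop-2-en-1-one | CN(C)/C=C/C(=O)c1ccc(OCOC)c(CC=C(C)C)c1O
F3 | step 9 | 2-[3,4-bis(methoxymethoxy)-5-(3-methylbut-2-enyl)phenyl]-7-(methoxymethoxy)-8-(3-methylbut-2-enyl)-4H-chromen-4-one | CC(C)=CCc1cc(-c2cc(=O)c3ccc(OCOC)c(CC=C(C)C)c3o2)cc(OCOC)c1OCOC
F4 | step 8 | 4-bromobenzene-1,2-diol | Oc1ccc(Br)cc1O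
F5 | step 8 | 5-bromo-3-(3-methylbut-2-enyl)benzene-1,2-diol | CC(C)=CCc1cc(Br)cc(O)c1O
F6 | step 8 | 5-bromo-1,2-bis(methoxymethoxy)-3-(3-methylbut-2-enyl)benzene | COCOc1cc(Br)cc(CC=C(C)C)c1OCOC
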